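The plan hinges on one observation about ring A. Its equatorial oxygen on C2 and the gem-dimethyl carbon C4 stand in a 1,3 relationship, so both can be tied together beforehand in a four-membered O-C2-C3-C4 ether. When Cp2TiCl breaks the C4-O side of that strained ring, C2 retains its oxygen while C4 becomes a tertiary radical, and the open E,E-polyene chain answers by making C4-C5 and C9-C10. Rings A and B and the centres C5, C9 and C10 thus arise in a single operation. The substrate is an acyclic C20 triene ending in a 2,2-dimethyloxetane on one side and the (13S)-vinyl carbinol on the other. Alkene migration and senecioylation complete the target.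

Key step: step 14

Remark: labdane numbering (C1 to C20) is used for all intermediates, acyclic ones included, and both enantiomers of sparteine are taken as purchasable.

Step 1
Reactants: 1 (2E,6E)-farnesol
Product: 2 (2S,3S)-2,3-epoxyfarnesol
Conditions: Ti(OiPr)4 (5 mol %), L-(+)-diethyl tartrate (6 mol %), t-BuOOH, 4 Å MS, CH2Cl2, −20 °C
Reagents that add atoms: tert-butyl hydroperoxide, CC(C)(C)OO
Why: Sharpless asymmetric epoxidation reacts only at the alkene next to the hydroxyl, and with an E-allylic alcohol the L-(+)-tartrate catalyst delivers oxygen to the face that gives the (2S,3S)-epoxide, which fixes the future C13.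

Step 2
Reactants: 2 (2S,3S)-2,3-epoxyfarnesol
Product: 3 (2R,3S)-2,3-epoxyfarnesyl iodide
Conditions: I2, PPh3, imidazole, THF, 0 °C, dark
Reagents that add atoms: iodine, II
Why: Appel-type iodination replaces the primary hydroxyl by SN2 at C1 under near-neutral conditions that leave the epoxide, both stereocentres (the C2 descriptor changes by priority only) and the remote alkenes untouched.

Step 3
Reactants: 3 (2R,3S)-2,3-epoxyfarnesyl iodide
Product: 4 (3S,6E)-nerolidol
Conditions: Zn dust, AcOH (2 equiv), EtOH, 0 °C to rt
Reagents that add atoms: none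
Why: Zinc inserts into the C-I bond and beta-elimination breaks only the secondary epoxide C-O bond (reductive opening of a 2,3-epoxy iodide), so the tertiary C-O bond and its S configuration pass unchanged into the vinyl carbinol.

Step 4
Reactants: 4 (3S,6E)-nerolidol
Product: 5 (3S,6E)-nerolidol triethylsilyl ether
Conditions: TESOTf, 2,6-lutidine, CH2Cl2, −78 to 0 °C
Reagents that add atoms: triethylsilyl trifluoromethanesulfonate, CC[Si](CC)(CC)OS(=O)(=O)C(F)(F)F
Why: Silylation of a hindered tertiary alcohol with a silyl triflate and a non-nucleophilic pyridine base is standard, removes the acidic proton before the organolithium chemistry and touches no stereocentre.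

Step 5
Reactants: 5 (3S,6E)-nerolidol triethylsilyl ether
Product: 7 (2E,6E,10S)-2,6,10-trimethyl-10-(triethylsilyloxy)dodeca-2,6,11-trien-1-ol, via enal 6 (not isolated)
Conditions: SeO2 (0.2 equiv), t-BuOOH (decane), CH2Cl2, 0 °C to rt, stopped at partial conversion; then NaBH4, EtOH, 0 °C
Reagents that add atoms: selenium dioxide, O=[Se]=O; tert-butyl hydroperoxide, CC(C)(C)OO
Why: Riley-type allylic oxidation (ene reaction, then [2,3]-shift) prefers the terminal, least hindered trisubstituted alkene and its E-methyl group (the future C1), the vinyl group has no allylic hydrogen, and borohydride returns over-oxidised enal 6 to the alcohol.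

Step 6
Reactants: 7 (2E,6E,10S)-2,6,10-trimethyl-10-(triethylsilyloxy)dodeca-2,6,11-trien-1-ol
Product: 8 methyl carbonate of 7
Conditions: ClCO2Me, pyridine, CH2Cl2, 0 °C
Reagents that add atoms: methyl chloroformate, COC(=O)Cl
Why: Acylation of the only free hydroxyl, a primary allylic one, with a chloroformate installs the leaving group needed for palladium.

Step 7
Reactants: 8 methyl carbonate of 7
Product: 9 C15 (E)-allylic pinacol boronate
Conditions: B2pin2, Pd2(dba)3 (2.5 mol %), DMSO, 50 °C
Reagents that add atoms: bis(pinacolato)diboron, CC1(C)OB(OC1(C)C)B1OC(C)(C)C(C)(C)O1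
Why: In this Miyaura-type allylic borylation zerovalent palladium ionises the carbonate, the released methoxide activates B2pin2 for transmetalation, and reductive elimination at the unsubstituted terminus gives the linear E-allylboronate, while the silylated vinyl carbinol offers no leaving group.

Step 8
Reactants: 10 3-methylbutane-1,3-diol
Product: 11 3-hydroxy-3-methylbutyl N,N-diisopropylcarbamate
Conditions: iPr2NCOCl (1.05 equiv), Et3N, DMAP (cat.), CH2Cl2, reflux
Reagents that add atoms: N,N-diisopropylcarbamoyl chloride, CC(C)N(C(C)C)C(=O)Cl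
Why: Carbamoylation with a bulky carbamoyl chloride discriminates cleanly between the unhindered primary and the tertiary hydroxyl.

Step 9
Reactants: 11 3-hydroxy-3-methylbutyl N,N-diisopropylcarbamate
Product: 12 3-methyl-3-(triethylsilyloxy)butyl N,N-diisopropylcarbamate
Conditions: TESOTf, 2,6-lutidine, CH2Cl2, 0 °C
Reagents that add atoms: triethylsilyl trifluoromethanesulfonate, CC[Si](CC)(CC)OS(=O)(=O)C(F)(F)F
Why: Silyl triflate silylation caps the tertiary hydroxyl so that s-BuLi meets only the carbamate-activated CH2, and the gamma position of the silyloxy group rules out beta-elimination of the carbanion.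

Step 10
Reactants: 12 3-methyl-3-(triethylsilyloxy)butyl N,N-diisopropylcarbamate; 9 C15 (E)-allylic pinacol boronate
Product: 16 (3S,6E,10E,13R)-3,15-bis(triethylsilyloxy)-3,7,11,15-tetramethylhexadeca-1,6,10-trien-13-ol, via lithiated carbamate 13 (not isolated), via boronate complex 14 (not isolated), via secondary boronic ester 15 (not isolated)
Conditions: 12 (1.3 equiv), s-BuLi, (+)-sparteine, Et2O, −78 °C; 9, −78 °C; MgBr2·OEt2, reflux; then NaOH, H2O2, THF, 0 °C to rt
Reagents that add atoms: hydrogen peroxide, OO
Why: In this sparteine-mediated asymmetric lithiation and lithiation-borylation (Matteson-type 1,2-metallate shift) s-BuLi/(+)-sparteine removes the pro-R hydrogen, 13 adds to boron with retention, the allyl group of 14 migrates anti to the departing carbamate and forms C1-C2 with inversion, and oxidation of 15 with retention gives the R alcohol at C2.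

Step 11
Reactants: 16 (3S,6E,10E,13R)-3,15-bis(triethylsilyloxy)-3,7,11,15-tetramethylhexadeca-1,6,10-trien-13-ol
Product: 17 (3S,6E,10E,13R)-3,7,11,15-tetramethylhexadeca-1,6,10-triene-3,13,15-triol
Conditions: TBAF (3 equiv), THF, rt to 40 °C
Reagents that add atoms: none
Why: Fluoride cleaves both tertiary silyl ethers under non-acidic conditions that the tertiary allylic alcohol tolerates, and desilylating before activation means that no sulfonate is exposed to basic fluoride.

Step 12
Reactants: 17 (3S,6E,10E,13R)-3,7,11,15-tetramethylhexadeca-1,6,10-triene-3,13,15-triol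
Product: 18 C2 (chain C13) methanesulfonate of 17
Conditions: MsCl (1.1 equiv), pyridine, CH2Cl2, 0 °C; used without chromatography
Reagents that add atoms: methanesulfonyl chloride, CS(=O)(=O)Cl
Why: Sulfonylation in pyridine is sterically selective for the single secondary hydroxyl over the two tertiary ones and does not break the C2-O bond, so the configuration is retained.

Step 13
Reactants: 18 C2 (chain C13) methanesulfonate of 17
Product: 19 (3S,6E,10E)-12-[(2S)-4,4-dimethyloxetan-2-yl]-3,7,11-trimethyldodeca-1,6,10-trien-3-ol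
Conditions: NaH (2.5 equiv), THF, 0 to 40 °C
Reagents that add atoms: none
Why: In this intramolecular Williamson etherification (4-exo-tet) the C4 alkoxide, pushed towards C2 by its gem-dimethyl group (Thorpe-Ingold effect), displaces the mesylate with inversion to set the S oxetane carbon, and a hydride base leaves no external base in solution for E2 loss of the mesylate.

Step 14
Reactants: 19 (3S,6E,10E)-12-[(2S)-4,4-dimethyloxetan-2-yl]-3,7,11-trimethyldodeca-1,6,10-trien-3-ol
Product: 21 (2R,5R,9R,10R,13S)-labda-8(17),14-diene-2,13-diol (ent-labdane series), via titanium alkoxide 20 (not isolated)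
Conditions: Cp2TiCl2 (3 equiv), Mn dust (8 equiv), degassed THF, rt until green; 19 in THF added in one portion (about 0.1 M in titanium), rt to 40 °C; aq. NaH2PO4
Reagents that add atoms: none
Why: Proposed new method: Cp2TiCl should coordinate the oxetane oxygen and, helped by ring strain, cleave the more substituted C4-O bond by single-electron transfer to give a C2 titanium alkoxide and a tertiary C4 radical; this radical closes ring A by 6-endo-trig addition to C5, the resulting tertiary C10 radical closes ring B by 6-endo-trig addition to C9, and the tertiary C8 radical is taken up by a second Cp2TiCl and sheds a C17 hydrogen to leave the C8-C17 methylene. The nearest known reaction types are the Cp2TiCl cascade of epoxypolyprenes to trans-decalins ending in an exocyclic alkene and the Cp2TiCl reductive opening of simple oxetanes to gamma-titanoxy radicals; their combination is untested. C5 is controlled by C2, because the chair-like closure of ring A places the bulky titanoxy group equatorial and so avoids a 1,3-diaxial contact with a C4 methyl and the C10 substituent. C10 and C9 are controlled by the second chair and by the E geometry of the C5-C10 and C8-C9 alkenes, which translate into a trans ring fusion with axial C20 and an equatorial C9 side chain. Chemoselective initiation is secured because the oxetane is the only group of 19 that trivalent titanium reduces at room temperature (the hindered C13 hydroxyl merely binds one extra equivalent), and endo regiochemistry because each trisubstituted alkene is attacked at its CH carbon to give a tertiary radical. Stopping after two rings is the selectivity that needs help, since vinyl carbinol termini can accept a slow 7-endo closure when little trivalent titanium is present; an excess of preformed Cp2TiCl at about 0.1 M therefore makes capture of the C8 radical the faster event.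

Step 15
Reactants: 21 (2R,5R,9R,10R,13S)-labda-8(17),14-diene-2,13-diol
Product: 22 (2R,5R,9R,10R,13S)-labda-7,14-diene-2,13-diol
Conditions: [N,N'-bis(3,5-di-tert-butylsalicylidene)cyclohexane-1,2-diaminato]CoCl (5 mol %), PhSiH3 (10 mol %), benzene, rt
Reagents that add atoms: none
Why: In this metal-hydride hydrogen-atom-transfer isomerisation the cobalt hydride adds a hydrogen atom to C17, divalent cobalt takes one back from the accessible C7 methylene rather than the hindered C9 methine, the trisubstituted product is inert to the catalyst, and addition to the vinyl group is merely reversible because C13 carries no hydrogen.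

Step 16
Reactants: 22 (2R,5R,9R,10R,13S)-labda-7,14-diene-2,13-diol; 23 3-methylbut-2-enoic acid
Product: 24 target, (2R,5R,9R,10R,13S)-13-hydroxylabda-7,14-dien-2-yl 3-methylbut-2-enoate
Conditions: 23 (1.2 equiv), DCC, DMAP (0.2 equiv), CH2Cl2, 0 °C to rt
Reagents that add atoms: 3-methylbut-2-enoic acid 23, CC(C)=CC(=O)O
Why: Steglich esterification acylates the unhindered equatorial secondary C2 hydroxyl with retention, whereas the tertiary allylic C13 hydroxyl is too hindered to react under these conditions.

Compound list
1 | (2E,6E)-farnesol | CC(C)=CCC/C(C)=C/CC/C(C)=C/CO | starting material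
2 | (2S,3S)-2,3-epoxyfarnesol | OC[C@@H]1O[C@@]1(C)CC/C=C(\C)CCC=C(C)C | intermediate
3 | (2R,3S)-2,3-epoxyfarnesyl iodide | IC[C@@H]1O[C@@]1(C)CC/C=C(\C)CCC=C(C)C | intermediate
4 | (3S,6E)-nerolidol | C=C[C@@](C)(O)CC/C=C(\C)CCC=C(C)C | intermediate
5 | (3S,6E)-nerolidol triethylsilyl ether | C=C[C@@](C)(O[Si](CC)(CC)CC)CC/C=C(\C)CCC=C(C)C | intermediate
6 | (2E,6E,10S)-2,6,10-trimethyl-10-(triethylsilyloxy)dodeca-2,6,11-trienal | C=C[C@@](C)(O[Si](CC)(CC)CC)CC/C=C(\C)CC/C=C(\C)C=O | intermediate
7 | (2E,6E,10S)-2,6,10-trimethyl-10-(triethylsilyloxy)dodeca-2,6,11-trien-1-ol | C=C[C@@](C)(O[Si](CC)(CC)CC)CC/C=C(\C)CC/C=C(\C)CO | intermediate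
8 | methyl carbonate of 7 | C=C[C@@](C)(O[Si](CC)(CC)CC)CC/C=C(\C)CC/C=C(\C)COC(=O)OC | intermediate
9 | C15 (E)-allylic pinacol boronate (boron on C1) | C=C[C@@](C)(O[Si](CC)(CC)CC)CC/C=C(\C)CC/C=C(\C)CB1OC(C)(C)C(C)(C)O1 | intermediate
10 | 3-methylbutane-1,3-diol | CC(C)(O)CCO | starting material
11 | 3-hydroxy-3-methylbutyl N,N-diisopropylcarbamate | CC(C)N(C(C)C)C(=O)OCCC(C)(C)O | intermediate
12 | 3-methyl-3-(triethylsilyloxy)butyl N,N-diisopropylcarbamate | CC(C)N(C(C)C)C(=O)OCCC(C)(C)O[Si](CC)(CC)CC | intermediate
13 | (R)-1-lithio derivative of 12 ((+)-sparteine complex) | [Li][C@@H](OC(=O)N(C(C)C)C(C)C)CC(C)(C)O[Si](CC)(CC)CC | intermediate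
14 | lithium boronate complex of 13 and 9 | C=C[C@@](C)(O[Si](CC)(CC)CC)CC/C=C(\C)CC/C=C(\C)C[B-]1(OC(C)(C)C(C)(C)O1)[C@@H](OC(=O)N(C(C)C)C(C)C)CC(C)(C)O[Si](CC)(CC)CC.[Li+] | intermediate
15 | secondary C2 pinacol boronic ester (boron where the hydroxyl of 16 will stand) | C=C[C@@](C)(O[Si](CC)(CC)CC)CC/C=C(\C)CC/C=C(\C)C[C@@H](B1OC(C)(C)C(C)(C)O1)CC(C)(C)O[Si](CC)(CC)CC | intermediate
16 | (3S,6E,10E,13R)-3,15-bis(triethylsilyloxy)-3,7,11,15-tetramethylhexadeca-1,6,10-trien-13-ol | C=C[C@@](C)(O[Si](CC)(CC)CC)CC/C=C(\C)CC/C=C(\C)C[C@@H](O)CC(C)(C)O[Si](CC)(CC)CC | intermediate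
17 | (3S,6E,10E,13R)-3,7,11,15-tetramethylhexadeca-1,6,10-triene-3,13,15-triol | C=C[C@@](C)(O)CC/C=C(\C)CC/C=C(\C)C[C@@H](O)CC(C)(C)O | intermediate
18 | C2 (chain C13) methanesulfonate of 17 | C=C[C@@](C)(O)CC/C=C(\C)CC/C=C(\C)C[C@@H](OS(C)(=O)=O)CC(C)(C)O | intermediate
19 | (3S,6E,10E)-12-[(2S)-4,4-dimethyloxetan-2-yl]-3,7,11-trimethyldodeca-1,6,10-trien-3-ol | C=C[C@@](C)(O)CC/C=C(\C)CC/C=C(\C)C[C@H]1CC(C)(C)O1 | intermediate
20 | chlorotitanocene C2 alkoxide of 21 | C=C[C@@](C)(O)CC[C@@H]1C(=C)CC[C@@H]2C(C)(C)C[C@@H]([O-])C[C@@]12C.[Ti+4].[Cl-].[cH-]1cccc1.[cH-]1cccc1 | intermediate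
21 | (2R,5R,9R,10R,13S)-labda-8(17),14-diene-2,13-diol (ent-labdane series, C2 hydroxyl equatorial) | C=C[C@@](C)(O)CC[C@@H]1C(=C)CC[C@@H]2C(C)(C)C[C@@H](O)C[C@@]12C | intermediate
22 | (2R,5R,9R,10R,13S)-labda-7,14-diene-2,13-diol | C=C[C@@](C)(O)CC[C@@H]1C(C)=CC[C@@H]2C(C)(C)C[C@@H](O)C[C@@]12C | intermediate
23 | 3-methylbut-2-enoic acid (senecioic acid) | CC(C)=CC(=O)O | starting material
24 | (2R,5R,9R,10R,13S)-13-hydroxylabda-7,14-dien-2-yl 3-methylbut-2-enoate (CNP0252389.1) | C=C[C@@](C)(O)CC[C@@H]1C(C)=CC[C@@H]2C(C)(C)C[C@@H](OC(=O)C=C(C)C)C[C@@]12C | target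

Total steps: 16. Longest linear sequence: 14 (steps 1 to 7, then 10 to 16).

Steps most likely to fail

1. Step 14.
- **What may go wrong:** Electron transfer to the oxetane may be too slow at a useful temperature. The C4 or C10 radical may be captured by titanium before the next ring has closed. The C8 radical may add to the vinyl group in a third, 7-endo closure.
- **Fallback (known reaction types only; sets out from 9, returns at 21):** The initiator is moved to the classical C3-C4 epoxide, the C2 oxygen travels along as a silyl ether, and the surplus C3 oxygen is deleted afterwards. 3-Methylbut-3-en-1-ol and iPr2NCOCl give 3-methylbut-3-enyl N,N-diisopropylcarbamate F1. Under the conditions of step 10, but with (−)-sparteine, this passes through the (S)-lithiated carbamate F2, the boronate complex F3 formed with 9 and the homoallylic boronic ester F4 to the methallyl carbinol F5. The C2 of F5 already has the configuration of the target, because no inversion follows. The catalyst of step 15 moves the 1,1-disubstituted alkene inward to the prenyl-type allylic alcohol F6. Hydroxyl-directed epoxidation with VO(acac)2 and t-BuOOH, steered by allylic 1,3-strain, gives the threo epoxy alcohol F7, and TESCl/imidazole gives the epoxy silyl ether F8. Cp2TiCl under the conditions of step 14 then performs the established epoxypolyene bicyclisation via the C3 titanium alkoxide F9 to the 3-hydroxy decalin F10, in which both ring A oxygens sit equatorial in the same chair. PhOC(S)Cl/DMAP gives the C3 phenyl thionocarbonate F11. Barton-McCombie reduction (Bu3SnH, AIBN, toluene, 80 °C) gives the bis(triethylsilyl) ether F12, and TBAF releases 21.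

2. Step 13.
- **What may go wrong:** E2 loss of methanesulfonic acid towards the allylic C1 hydrogens (conjugated diene formation) may outrun the 4-exo-tet closure. So may Grob-type fragmentation of the metal alkoxide, with loss of acetone.
- **Fallback (sets out from 16, returns at 19):** Activation and unmasking are reversed, so that the nucleophile is released only once the leaving group is in place, and neither a selective sulfonylation nor a metal hydride is needed. The single free hydroxyl of 16 is mesylated (MsCl, Et3N, CH2Cl2, −30 °C) to the bis(triethylsilyl) mesylate F13. Fluoride (TBAF or TASF, THF, 0 °C to rt) then strips silicon from the C4 oxygen. The alkoxide formed at low stationary concentration closes the ring with the same inversion, and the C13 silyl ether falls in the same pot.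

3. Step 15.
- **What may go wrong:** Hydrogen abstraction may occur at the C9 methine instead of C7, which moves the alkene to the tetrasubstituted C8-C9 position and erases C9. The reaction may stall. The C8 radical may be diverted towards the vinyl group.
- **Fallback (sets out from 21, returns at 24):** The alkene is moved by an oxidation and reductive 1,3-transposition pair that can only deliver the C7-C8 isomer. 21 is esterified first, as in step 16, to the exocyclic senecioate F14. SeO2/t-BuOOH hydroxylates the allylic C7 methylene to the axial 7-hydroxy ester F15. Mitsunobu displacement with 2-nitrobenzenesulfonylhydrazide (PPh3, DEAD, THF, −30 °C) gives the N-allylic sulfonylhydrazine F16, which on warming loses the sulfinic acid to give the allylic diazene F17. Retro-ene loss of nitrogen from F17 transfers hydrogen to C17 and places the double bond between C7 and C8, giving 24 directly. The tertiary C13 hydroxyl takes no part in the Mitsunobu step.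

Further compounds
F1 | step 14 | 3-methylbut-3-enyl N,N-diisopropylcarbamate | C=C(C)CCOC(=O)N(C(C)C)C(C)C
F2 | step 14 | (S)-1-lithio derivative of F1 ((−)-sparteine complex) | [Li][C@H](OC(=O)N(C(C)C)C(C)C)CC(C)=C
F3 | step 14 | lithium boronate complex of F2 and 9 | C=C[C@@](C)(O[Si](CC)(CC)CC)CC/C=C(\C)CC/C=C(\C)C[B-]1(OC(C)(C)C(C)(C)O1)[C@H](OC(=O)N(C(C)C)C(C)C)CC(C)=C.[Li+]
F4 | step 14 | homoallylic C2 pinacol boronic ester with methallyl terminus | C=C[C@@](C)(O[Si](CC)(CC)CC)CC/C=C(\C)CC/C=C(\C)C[C@H](B1OC(C)(C)C(C)(C)O1)CC(C)=C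
F5 | step 14 | (3S,6E,10E,13R)-3,7,11,15-tetramethyl-3-(triethylsilyloxy)hexadeca-1,6,10,15-tetraen-13-ol | C=C[C@@](C)(O[Si](CC)(CC)CC)CC/C=C(\C)CC/C=C(\C)C[C@H](O)CC(C)=C
F6 | step 14 | (3S,6E,10E,13S)-3,7,11,15-tetramethyl-3-(triethylsilyloxy)hexadeca-1,6,10,14-tetraen-13-ol | C=C[C@@](C)(O[Si](CC)(CC)CC)CC/C=C(\C)CC/C=C(\C)C[C@H](O)C=C(C)C
F7 | step 14 | threo (13S,14R)-14,15-epoxide of F6 | C=C[C@@](C)(O[Si](CC)(CC)CC)CC/C=C(\C)CC/C=C(\C)C[C@H](O)[C@H]1OC1(C)C
F8 | step 14 | C2 (chain C13) triethylsilyl ether of F7 | C=C[C@@](C)(O[Si](CC)(CC)CC)CC/C=C(\C)CC/C=C(\C)C[C@H](O[Si](CC)(CC)CC)[C@H]1OC1(C)C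
F9 | step 14 | chlorotitanocene C3 alkoxide of F10 | C=C[C@@](C)(O[Si](CC)(CC)CC)CC[C@@H]1C(=C)CC[C@@H]2C(C)(C)[C@H]([O-])[C@@H](O[Si](CC)(CC)CC)C[C@@]12C.[Ti+4].[Cl-].[cH-]1cccc1.[cH-]1cccc1
F10 | step 14 | 2,13-bis(triethylsilyloxy)-ent-labda-8(17),14-dien-3-ol (C2 and C3 oxygens trans-diequatorial) | C=C[C@@](C)(O[Si](CC)(CC)CC)CC[C@@H]1C(=C)CC[C@@H]2C(C)(C)[C@H](O)[C@@H](O[Si](CC)(CC)CC)C[C@@]12C
F11 | step 14 | C3 O-phenyl thionocarbonate of F10 | C=C[C@@](C)(O[Si](CC)(CC)CC)CC[C@@H]1C(=C)CC[C@@H]2C(C)(C)[C@H](OC(=S)Oc3ccccc3)[C@@H](O[Si](CC)(CC)CC)C[C@@]12C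
F12 | step 14 | 2,13-bis(triethylsilyl) ether of 21 | C=C[C@@](C)(O[Si](CC)(CC)CC)CC[C@@H]1C(=C)CC[C@@H]2C(C)(C)C[C@@H](O[Si](CC)(CC)CC)C[C@@]12C
F13 | step 13 | C2 (chain C13) methanesulfonate of 16 | C=C[C@@](C)(O[Si](CC)(CC)CC)CC/C=C(\C)CC/C=C(\C)C[C@@H](OS(C)(=O)=O)CC(C)(C)O[Si](CC)(CC)CC
F14 | step 15 | C2 3-methylbut-2-enoate of 21 | C=C[C@@](C)(O)CC[C@@H]1C(=C)CC[C@@H]2C(C)(C)C[C@@H](OC(=O)C=C(C)C)C[C@@]12C
F15 | step 15 | 7-hydroxy derivative of F14 (axial hydroxyl, same face as H5 and H9) | C=C[C@@](C)(O)CC[C@@H]1C(=C)[C@@H](O)C[C@@H]2C(C)(C)C[C@@H](OC(=O)C=C(C)C)C[C@@]12C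
F16 | step 15 | C7 N-(2-nitrobenzenesulfonyl)hydrazine from F15 (inverted at C7) | C=C[C@@](C)(O)CC[C@@H]1C(=C)[C@H](N(N)S(=O)(=O)c3ccccc3[N+](=O)[O-])C[C@@H]2C(C)(C)C[C@@H](OC(=O)C=C(C)C)C[C@@]12C
F17 | step 15 | C7 allylic diazene from F16 | C=C[C@@](C)(O)CC[C@@H]1C(=C)[C@H](N=N)C[C@@H]2C(C)(C)C[C@@H](OC(=O)C=C(C)C)C[C@@]12C
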